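## Retrosynthetic overview
1. Target ⇒ hydrogenolysis of a "twin", in which two copies of the target are joined through their phenol oxygens by one p-xylylene unit. The linker is the phenol protecting group.
2. Twin bis-oxolane ⇒ cut C3–C4 in both halves to reach an open-chain tetraene made of two bis(1-arylallyl) ether units. One hydrogen-atom-initiated 5-exo radical closure forms both oxolane rings, all four methyl groups and C3/C4 of both halves.
3. Tetraene ⇒ cut both O–C5 bonds. This is an iridium-catalysed asymmetric allylic etherification of the twin (S,S)-allylic alcohol with a trimethoxycinnamyl carbonate, and it sets C5.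
4. Twin alcohol ⇒ catalytic asymmetric vinyl addition (sets C2) to the twin dialdehyde ⇒ 3-hydroxy-4,5-dimethoxybenzaldehyde + 1,4-bis(bromomethyl)benzene.
5. Ring order: all benzene rings are bought, the two oxolane rings are closed together late in the route, and no ring is made afterwards.

Assumption: 1, 2 and 5 are catalogue chemicals, and the named ligand enantiomers give the configurations drawn; if a sense of induction proves opposite, the mirror-image ligand is used and nothing else changes.

## Route

Step 1
Reactants: 1 3-hydroxy-4,5-dimethoxybenzaldehyde (2.05 equiv); 2 1,4-bis(bromomethyl)benzene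
Product: 3 twin dialdehyde 3,3'-[1,4-phenylenebis(methyleneoxy)]bis(4,5-dimethoxybenzaldehyde)
Conditions: K2CO3, DMF, 60 °C
Reagents that add atoms: none
Why: Williamson ether synthesis, in which the phenoxide of 1 displaces both benzylic bromides of 2, so one cheap linker masks two phenols and no stereocentre is formed.

Step 2
Reactants: 3 twin dialdehyde
Product: 4 twin allylic alcohol (1S,1'S)-1,1'-{1,4-phenylenebis[methyleneoxy(4,5-dimethoxybenzene-3,1-diyl)]}bis(prop-2-en-1-ol)
Conditions: CH2=CHMgBr, ZnCl2, THF, then 1,4-dioxane and filtration of the magnesium salts; (−)-MIB [(2S)-3-exo-morpholinoisoborneol] 10 mol%, toluene, −20 to 0 °C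
Reagents that add atoms: vinylmagnesium bromide, C=C[Mg]Br
Why: Amino-alcohol-catalysed enantioselective organozinc 1,2-addition (Noyori/Oppolzer type), in which the MIB–zinc complex delivers vinyl to the Si face of each aldehyde and sets the future C2 of both halves as S.

Step 3
Reactants: 5 methyl (E)-3-(3,4,5-trimethoxyphenyl)prop-2-enoate
Product: 6 (E)-3-(3,4,5-trimethoxyphenyl)prop-2-en-1-ol
Conditions: i-Bu2AlH (2.2 equiv), CH2Cl2, −78 °C
Reagents that add atoms: none
Why: 1,2-selective aluminium hydride reduction of a conjugated ester to the allylic alcohol, which leaves the E alkene and the aryl methyl ethers untouched.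

Step 4
Reactants: 6 (E)-3-(3,4,5-trimethoxyphenyl)prop-2-en-1-ol
Product: 7 tert-butyl (E)-3-(3,4,5-trimethoxyphenyl)prop-2-en-1-yl carbonate
Conditions: Boc2O, DMAP (5 mol%), THF, 0 °C to rt
Reagents that add atoms: di-tert-butyl dicarbonate, CC(C)(C)OC(=O)OC(=O)OC(C)(C)C
Why: DMAP-catalysed O-acylation, chosen because the tert-butyl carbonate later releases only the non-competing tert-butoxide.

Step 5
Reactants: 4 twin allylic alcohol; 7 tert-butyl cinnamyl-type carbonate (2.6 equiv)
Product: 9 twin tetraene 1,4-bis({2,3-dimethoxy-5-[(1S)-1-{[(1R)-1-(3,4,5-trimethoxyphenyl)prop-2-en-1-yl]oxy}prop-2-en-1-yl]phenoxy}methyl)benzene, via twin copper alkoxide 8 (not isolated)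
Conditions: n-BuLi (2.0 equiv), THF, 0 °C; CuI (2.0 equiv); then 7, [Ir(cod)Cl]2 (4 mol%), (Ra,Rc,Rc)-O,O'-(1,1'-binaphthalene-2,2'-diyl) N,N-bis(1-phenylethyl)phosphoramidite (8 mol%), THF, 0 °C to rt
Reagents that add atoms: copper iodide (CuI), [Cu]I (its copper is found in 8 only)
Why: Hartwig-type iridium-catalysed asymmetric allylic etherification, in which the soft copper alkoxide attacks the aryl-bearing end of the π-allyl iridium complex from outside the metal, so the catalyst sets each new C–O centre (future C5) as R while the C–O bond of 4 (future C2, S) is never broken.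

Step 6
Reactants: 9 twin tetraene
Product: 10 twin bis-oxolane 1,4-bis({5-[(2S,3S,4R,5R)-3,4-dimethyl-5-(3,4,5-trimethoxyphenyl)oxolan-2-yl]-2,3-dimethoxyphenoxy}methyl)benzene
Conditions: Fe(acac)3 (30 mol%), PhSH (20 mol%), PhSiH3 (6 equiv), EtOH/THF 1:1, 0.005 M, 40 °C, argon
Reagents that add atoms: none
Why: Proposed new method: a hydride of trivalent iron (from Fe(acac)3 and PhSiH3) gives a hydrogen atom to the CH2 end of either vinyl group of each half (first methyl), the secondary 2-(allyloxy)alkyl radical closes 5-exo-trig faster than the dilute thiol can quench it, and PhSH then caps the primary radical (second methyl), so two oxolane rings form in one operation; in the Beckwith–Houk chair both aryl groups sit pseudo-equatorial, which places each methyl trans to its neighbouring aryl and the two methyls cis (3S,4R), and the closest known reaction type is metal-hydride hydrogen-atom-transfer hydrogenation with a thiol co-catalyst, in which 1,6-dienes cyclise as radical clocks.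

Step 7
Reactants: 10 twin bis-oxolane
Product: 11 target 5-[(2S,3S,4R,5R)-3,4-dimethyl-5-(3,4,5-trimethoxyphenyl)oxolan-2-yl]-2,3-dimethoxyphenol (2 equiv per twin)
Conditions: H2 (1 atm), 10% Pd/C, EtOAc/EtOH, rt, neutral
Reagents that add atoms: none
Why: Catalytic hydrogenolysis of the two aryl benzyl-type ethers, which cleave far faster than the hindered secondary C–O bonds of the oxolane under neutral conditions, so no stereocentre is touched and any minor 3,4-trans isomer from step 6 is removed by chromatography at this monomer stage.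

## Compound list
1 | 3-hydroxy-4,5-dimethoxybenzaldehyde | O=Cc1cc(O)c(OC)c(OC)c1 | starting material
2 | 1,4-bis(bromomethyl)benzene | BrCc1ccc(CBr)cc1 | starting material
3 | twin dialdehyde, 3,3'-[1,4-phenylenebis(methyleneoxy)]bis(4,5-dimethoxybenzaldehyde) | O=Cc1cc(OC)c(OC)c(OCc2ccc(COc3cc(C=O)cc(OC)c3OC)cc2)c1 | intermediate
4 | twin (S,S)-allylic alcohol | COc1cc([C@H](C=C)O)cc(OCc2ccc(COc3cc([C@H](C=C)O)cc(OC)c3OC)cc2)c1OC | intermediate
5 | methyl (E)-3-(3,4,5-trimethoxyphenyl)prop-2-enoate | COC(=O)/C=C/c1cc(OC)c(OC)c(OC)c1 | starting material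
6 | (E)-3-(3,4,5-trimethoxyphenyl)prop-2-en-1-ol | OC/C=C/c1cc(OC)c(OC)c(OC)c1 | intermediate
7 | tert-butyl (E)-3-(3,4,5-trimethoxyphenyl)prop-2-en-1-yl carbonate | CC(C)(C)OC(=O)OC/C=C/c1cc(OC)c(OC)c(OC)c1 | intermediate
8 | twin copper alkoxide of 4 (not isolated) | COc1cc([C@H](C=C)O[Cu])cc(OCc2ccc(COc3cc([C@H](C=C)O[Cu])cc(OC)c3OC)cc2)c1OC | intermediate
9 | twin tetraene, each half (S) at the linked-aryl carbon and (R) at the trimethoxyphenyl carbon | COc1cc([C@H](C=C)O[C@@H](c2cc(OC)c(OC)c(OC)c2)C=C)cc(OCc2ccc(COc3cc([C@H](C=C)O[C@@H](c4cc(OC)c(OC)c(OC)c4)C=C)cc(OC)c3OC)cc2)c1OC | intermediate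
10 | twin bis-oxolane, each ring (2S,3S,4R,5R) | COc1cc([C@H]2O[C@@H](c3cc(OC)c(OC)c(OC)c3)[C@H](C)[C@@H]2C)cc(OCc2ccc(COc3cc([C@H]4O[C@@H](c5cc(OC)c(OC)c(OC)c5)[C@H](C)[C@@H]4C)cc(OC)c3OC)cc2)c1OC | intermediate
11 | 5-[(2S,3S,4R,5R)-3,4-dimethyl-5-(3,4,5-trimethoxyphenyl)oxolan-2-yl]-2,3-dimethoxyphenol | COc1cc([C@H]2O[C@@H](c3cc(OC)c(OC)c(OC)c3)[C@H](C)[C@@H]2C)cc(O)c1OC | target

## Count and risks
Total steps: 7. Longest linear sequence: 5 (steps 1, 2, 5, 6, 7; the branch 3, 4, 5, 6, 7 is equally long).

**Step 6 (most likely to fail).**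
- Risks: slow hydrogen-atom transfer to monosubstituted alkenes, plain hydrogenation before ring closure, or alkene migration into the doubly activated C–H.
- The fallback sets out from 9 and comes back at 11.
- The radical is started by sulfur instead of hydrogen. PhSH is added by syringe pump with AIBN in benzene at 80 °C.
- The thiyl radical adds reversibly to a terminal CH2, the same 5-exo closure follows, and PhSH caps the primary radical.
- This gives the twin bis(phenylthiomethyl) bis-oxolane F1. It is drawn with sulfur on the methyl next to C5; the regioisomers with sulfur on the other methyl converge to the same product.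
- W-2 Raney Ni in EtOH then cleaves all C–S bonds and the xylylene ethers in one pot. The electron-rich oxolane C–O bonds are spared, as dimethoxybenzyl-type ethers are under these conditions.

**Step 5.**
- Risks: a hindered secondary benzylic alkoxide as the limiting nucleophile, branched/linear ratio, and a two-fold reaction.
- The fallback sets out from 4 (as its copper alkoxide 8) and comes back at 9.
- Catalyst control is replaced by stereospecific substitution.
- 3,4,5-Trimethoxybenzaldehyde is vinylated with divinylzinc and (+)-MIB to give (R)-1-(3,4,5-trimethoxyphenyl)prop-2-en-1-ol F2.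
- ClCO2Me and pyridine convert F2 into (R)-methyl 1-(3,4,5-trimethoxyphenyl)prop-2-en-1-yl carbonate F3.
- RhCl(PPh3)3 modified by P(OMe)3 couples F3 with 8 in an Evans-type regio- and enantiospecific allylic etherification, with net retention at the branched carbon.

**Step 2.**
- Risks: the need for salt-free divinylzinc, the poor solubility of 3, and ee on an electron-rich aldehyde.
- The fallback sets out from 3 and comes back at 4.
- Asymmetric C–C bond formation is replaced by asymmetric ketone reduction.
- Vinylmagnesium bromide alone gives the stereorandom twin allylic alcohol F4.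
- MnO2 in CH2Cl2 oxidises F4 to the twin bis(aryl vinyl ketone) F5.
- (R)-Me-CBS oxazaborolidine with BH3·SMe2 at −30 °C reduces both ketones 1,2 from the same face to the (S,S)-diol.

## Further compounds
F1 | step 6 | twin bis(phenylthiomethyl) bis-oxolane, ring carbons arranged in space as in 10 | COc1cc([C@H]2O[C@@H](c3cc(OC)c(OC)c(OC)c3)[C@H](CSc3ccccc3)[C@@H]2C)cc(OCc2ccc(COc3cc([C@H]4O[C@@H](c5cc(OC)c(OC)c(OC)c5)[C@H](CSc5ccccc5)[C@@H]4C)cc(OC)c3OC)cc2)c1OC
F2 | step 5 | (R)-1-(3,4,5-trimethoxyphenyl)prop-2-en-1-ol | O[C@@H](c1cc(OC)c(OC)c(OC)c1)C=C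
F3 | step 5 | (R)-methyl 1-(3,4,5-trimethoxyphenyl)prop-2-en-1-yl carbonate | COC(=O)O[C@@H](c1cc(OC)c(OC)c(OC)c1)C=C
F4 | step 2 | stereorandom twin allylic alcohol | COc1cc(C(O)C=C)cc(OCc2ccc(COc3cc(C(O)C=C)cc(OC)c3OC)cc2)c1OC
F5 | step 2 | twin bis(aryl vinyl ketone) | COc1cc(C(=O)C=C)cc(OCc2ccc(COc3cc(C(=O)C=C)cc(OC)c3OC)cc2)c1OC
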